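All runs stem from a simulated flask with constants of no real substance.

Time is the first question: has a flask stopped by the asked 2.5 d?

common to all: Ja 27 µM; Je 38 µM
- autumn: Jb 0.14 M; Jd 0.15 M; temperature 0 °C; run made earlier
- dusk: Jb 0.14 M; Jd 0.18 M; temperature 11 °C; run made earlier
- winter: Jb 0.12 M; Jd 0.133 M; temperature 0 °C; run made earlier
- grey: Jb 0.10 M; Jd 0.200 M; temperature 5 °C; time 2.5 d
- violet: Jb 0.14 M; Jd 0.133 M; temperature 5 °C; time 2.5 d

| run | time / h | Jj / % |
|---|---|---|
| autumn | 8.00 | 16.9 |
| autumn | 15.0 | 21.2 |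
| autumn | 25.0 | 26.9 |
| autumn | 30.0 | 28.2 |
| autumn | 40.0 | 27.2 |
| dusk | 8.00 | 31.1 |
| dusk | 15.0 | 35.9 |
| dusk | 25.0 | 32.1 |
| dusk | 30.0 | 32.0 |
| dusk | 40.0 | 31.6 |
| winter | 3.00 | 9.6 |
| winter | 6.00 | 15.5 |
| winter | 12.0 | 22.3 |
| winter | 20.0 | 28.0 |
| winter | 40.0 | 34.1 |

(scatter of a reading: 1 percentage point)

* which one finishes higher in amount of Jj, in percent of the Jb charged ("neither" within 2 percentage points) (grey / violet / neither)
* amount of Jj at the end, in percent of the Jb charged, grey
* amount of Jj at the end, in percent of the Jb charged, violet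



Has it stopped? The autumn flask at 0 °C reads 28.2% at 30.0 h and 27.2% at 40.0 h, and the dusk flask at 11 °C is level from 25.0 h on, so a flask at 5 °C should be level well before 2.5 d.

Level at what? Not at a fixed percentage: the winter flask, charged with less Jb, reaches 34.1% at 40.0 h, higher than autumn's 27.2%. Multiply by the charges and the two nearly meet: [Jj] is 0.0409 M in winter against 0.0388 M in autumn, taken as the mean of its last two readings.

And temperature? Dusk's readings from 25.0 h on average 0.0447 M. A straight line between autumn and dusk gives 0.0415 M at 5 °C. That is the ceiling, the [Jj] at which I expect a flask at 5 °C to stop.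

Where is that weakest? Dusk also held more Jd than autumn, so the step may belong to Jd and not to temperature. Winter held less Jd and less Jb than autumn without a lower [Jj], so I read no strong effect of Jd, but two settings differ there, winter's last reading still stands above its 28.0% at 20.0 h, the scatter of 1 percentage point leaves room, and grey's 0.200 M lies beyond the charges tried.

Where does control change hands? A percentage of the charge stops at 100%, so I take the ceiling over the [Jb] charged while that [Jb] stands above the ceiling; below that crossing, the Jb charged is what bounds [Jj]. Grey's 0.10 M and violet's 0.14 M both stand above it, so I commit to 41.5% for grey and 29.6% for violet. Grey leads by 12 points, against a margin of 2 points.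

The forecast stands a little above my figures, with grey ahead, 42% (36% to 50%) for grey and 30% (26% to 35%) for violet, since dusk's overshoot “looks like a ceiling in absolute concentration”.

The flask gives grey ahead, with 43.8% for grey and 29.0% for violet.

    Ja → Jc (k = 4.40 × 10⁻⁶ /s, Ea = 222 kJ/mol)
    Jb + Ja ⇌ Jg (K = 98.0 /M, k = 440 /M/s, Ea = 36.0 kJ/mol, ΔH = −1.00 kJ/mol)
    Jd + Jg ⇌ Jh (K = 17.0 /M, k = 360 /M/s, Ea = 36.0 kJ/mol, ΔH = −15.0 kJ/mol)
    Jh → Ja + Jj (k = 0.130 /s, Ea = 82.0 kJ/mol)
    Ja + Je ⇌ Jk (K = 11000 /M, k = 10.0 /M/s, Ea = 42.0 kJ/mol, ΔH = −11.0 kJ/mol)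
    2 Jd → Jf (k = 7.40 × 10⁻⁴ /M/s, Ea = 62.0 kJ/mol)
    (constants at 5 °C)

Read back as [Jj] at the end, grey stands at 0.0438 M and violet at 0.0406 M, on either side of the 0.0415 M reckoned. In grey, Jd is the limiting reagent, with 0% left at 2.50 d. Of its charge, 0.156 M went into Jf, 3.57 times the Jd that became Jj. A neighbour flask, grey's recipe with 0.025 M of Jb, stands below the crossing: it gives 99.6%, with 0.45% of its Jb left.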